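Readings and results are simulated from invented constants, noise included.

A small charge of reagent is where to start, because the flask stands between two runs that differ in that charge.

in all of them: substrate 0.32 M

| run | reagent | free catalyst | remark |
|---|---|---|---|
| dawn | 0.080 M | 8 mM | run made earlier |
| summer | 0.32 M | 8 mM | run made earlier |
| flask | 0.160 M | 8.0 mM |  |

| run | time / min | target / % | substrate / % |
|---|---|---|---|
| dawn | 0.667 | 5.6 | 95.6 |
| dawn | 1.50 | 10.4 | 90.7 |
| dawn | 3.00 | 12.7 | 86.7 |
| dawn | 5.00 | 13.9 | 86.3 |
| summer | 0.667 | 15.4 | 86.9 |
| summer | 1.50 | 16.6 | 82.9 |
| summer | 3.00 | 23.6 | 77.8 |
| summer | 5.00 | 22.6 | 76.6 |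

(scatter of a reading: 1 percentage point)

- apparent order in free catalyst when 5.0% of the substrate are converted (percent change of the rate of making target for one percent more free catalyst charged)
- factor on the rate of making target when 5.0% of the substrate are converted if reagent is charged twice over

- steps thought possible: substrate + catalyst intermediate A <-> catalyst intermediate B; reagent + free catalyst <-> catalyst intermediate A; catalyst intermediate D -> free catalyst + target; catalyst intermediate C -> by-product + catalyst intermediate D; catalyst intermediate B <-> catalyst intermediate C; 2 reagent -> self-condensation product
- no earlier run changes the charge of free catalyst; that part of a forecast is a guess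

The dawn run stops near 13.9% of the substrate charged, which is 55.6% of its reagent charge. The summer run, with 4.00 times the reagent, stops near 22.6%, which is 22.6% of its reagent charge. Substrate is still at hand in both, at 86.3% and 76.6%, so I look to reagent for the stop. Self-condensation takes reagent two at a time, so its rate goes with the square of reagent, and that fits the summer run keeping the smaller share.

The rate asked for belongs to the early minutes, so go to logarithms at the first reading, 0.667 min, where the target stands at 5.6% in dawn and 15.4% in summer. The logarithm of that ratio over the logarithm of the charge ratio gives 0.730, the reagent order: the percent change of early target for one percent more reagent charged. A scatter of 1 percentage point on the dawn reading makes this order a soft number. Charged twice over, the flask has the summer charge of reagent, and two raised to the reagent order gives my factor, 1.66. No run varies free catalyst, so any order there is a guess.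

The forecast gave 1.4 for free catalyst, holding that “More catalyst beats self-condensation”, and 1.8 for the reagent factor, above my factor.

    substrate + catalyst intermediate A ⇌ catalyst intermediate B (K = 0.787 M⁻¹, k = 35.9 M⁻¹ s⁻¹)
    reagent + free catalyst ⇌ catalyst intermediate A (K = 1.47 M⁻¹, k = 50.2 M⁻¹ s⁻¹)
    catalyst intermediate D → free catalyst + target (k = 3.93 s⁻¹)
    catalyst intermediate C → by-product + catalyst intermediate D (k = 4.02 s⁻¹)
    catalyst intermediate B ⇌ catalyst intermediate C (K = 13.0, k = 5.31 s⁻¹)
    2 reagent → self-condensation product (k = 0.139 M⁻¹ s⁻¹)

The flask gives 1.67 for the reagent factor, against my 1.66, and 1.4 for free catalyst. At 4.00 min the flask holds 1.77% of its reagent and 81.9% of its substrate, so reagent is the limiting reagent. Now use the reagent order on dawn, which has half the reagent of the flask. The flask's 0.0519 M min⁻¹ at 5.0% conversion, divided by the substrate charge and by 1.66, gives my estimate for the dawn run, as a fraction of the substrate charge per minute, 0.0978 min⁻¹. Held steady, that rate covers 5.0% in 0.511 min, and the dawn run reads 5.6% at 0.667 min.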